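**Strategy**

The route rests on one disconnection: the C2–C3 bond between the two stereocentres is cut together with the O1′–C2′ bond of the 5,5-dimethylfuran-2(5H)-ylidene ring. The precursor is an aldol-derived 3-hydroxy-1,5-diene acid carrying a 3,3-dimethyl-2-alkynyloxirane. Its anionic oxy-Cope shift forges C2–C3 with both stereocentres and the 1,1-disubstituted alkene and unveils an aldehyde enolate, which opens the oxirane through the alkyne and lets the freed alkoxide close on the cumulene, so the oxirane grows into the five-membered O1′–C2′(=C4)–C3′H=C4′H–C5′Me2 ring. The step exploits the vinylogous formate O1′–C2′=C4–C5HO and the 1,5-relationship of carboxyl and formyl carbons across C2–C3.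

Key step: step 12

Remark: the target is numbered as a pentanoic acid (C1 carboxyl to C5 formyl, ring atoms primed). The oxirane CH carbon of 16–19 is racemic or epimeric and is written without descriptor, because step 12 turns it into the sp2 ring carbon C3′; 19 is also a mixture at its formyl-bearing carbon.

**Route**

Step 1
Reactants: 1 2-(3-chloropropyl)-2-methyl-1,3-dioxolane; 2 diketene (4-methylideneoxetan-2-one)
Product: 4 3-methylidene-6-(2-methyl-1,3-dioxolan-2-yl)hexanoic acid, via Grignard reagent 3 (not isolated)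
Conditions: Mg, THF, 50 °C; then 2, NiCl2 (5 mol %), THF, 0 °C; cold 1 M HCl to pH 3
Reagents that add atoms: none
Why: The Grignard reagent 3 should couple with diketene at the vinylic C–O bond under nickel catalysis (Kumada-type ring-opening cross-coupling) to give the 3-methylidene acid directly; no stereocentre is formed.

Step 2
Reactants: 4 3-methylidene-6-(2-methyl-1,3-dioxolan-2-yl)hexanoic acid
Product: 5 methyl 3-methylidene-6-(2-methyl-1,3-dioxolan-2-yl)hexanoate
Conditions: Me3SiCHN2, PhMe/MeOH (4:1), 0 °C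
Reagents that add atoms: trimethylsilyldiazomethane, C[Si](C)(C)C=[N+]=[N-]
Why: Methylation of the acid with trimethylsilyldiazomethane is neutral, so the β,γ-alkene should stay out of conjugation.

Step 3
Reactants: 5 methyl 3-methylidene-6-(2-methyl-1,3-dioxolan-2-yl)hexanoate
Product: 6 1-methoxy-3-[3-(2-methyl-1,3-dioxolan-2-yl)propyl]-1-(trimethylsilyloxy)buta-1,3-diene (silyl dienolate; ketene-acetal geometry not controlled)
Conditions: LiN(iPr)2, THF, −78 °C; Me3SiCl, −78 → 0 °C
Reagents that add atoms: chlorotrimethylsilane, C[Si](C)(C)Cl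
Why: Kinetic deprotonation at the doubly activated C2 and O-silylation (silyl ketene acetal formation) should give the cross-conjugated silyl dienolate.

Step 4
Reactants: 7 4,4-diethoxybut-1-yne
Product: 8 5,5-diethoxypent-2-yn-1-ol
Conditions: n-BuLi, THF, −78 °C; (CH2O)n, −78 → 23 °C; H2O
Reagents that add atoms: paraformaldehyde (as formaldehyde), C=O
Why: Addition of the lithium acetylide to formaldehyde (hydroxymethylation) introduces the future formyl carbon.

Step 5
Reactants: 8 5,5-diethoxypent-2-yn-1-ol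
Product: 10 (2E)-5,5-diethoxy-2-iodopent-2-en-1-ol, via vinylstannane 9 (not isolated)
Conditions: Bu3SnH, PdCl2(PPh3)2 (2 mol %), THF, 0 °C; then I2, CH2Cl2, 0 °C
Reagents that add atoms: iodine, II
Why: Palladium-catalysed hydrostannation adds H and Sn syn with tin on the carbinol-proximal carbon, and iododestannylation occurs with retention, so CH2OH should end cis to the C4 chain (2E).

Step 6
Reactants: 11 ethynyltrimethylsilane; 12 1-bromo-2-methylprop-1-ene
Product: 13 trimethyl(4-methylpent-3-en-1-yn-1-yl)silane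
Conditions: PdCl2(PPh3)2 (2 mol %), CuI (4 mol %), Et3N, 50 °C (sealed)
Reagents that add atoms: none
Why: Sonogashira coupling of the terminal alkyne with the alkenyl bromide.

Step 7
Reactants: 10 (2E)-5,5-diethoxy-2-iodopent-2-en-1-ol; 13 trimethyl(4-methylpent-3-en-1-yn-1-yl)silane
Product: 14 (2Z)-5,5-diethoxy-2-(4-methylpent-3-en-1-yn-1-yl)pent-2-en-1-ol
Conditions: Pd(PPh3)4 (5 mol %), CuI (10 mol %), CsF, Et3N, DMF, 23 °C
Reagents that add atoms: none
Why: Fluoride-promoted desilylative Sonogashira coupling passes the alkynyl group from silicon via copper to the alkenyl iodide with retention of alkene geometry and avoids the volatile free enyne.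

Step 8
Reactants: 14 (2Z)-5,5-diethoxy-2-(4-methylpent-3-en-1-yn-1-yl)pent-2-en-1-ol
Product: 15 (2Z)-5,5-diethoxy-2-(4-methylpent-3-en-1-yn-1-yl)pent-2-enal
Conditions: Dess–Martin periodinane, NaHCO3, CH2Cl2, 0 °C
Reagents that add atoms: none
Why: Dess–Martin oxidation of the primary allylic alcohol under buffered, non-nucleophilic conditions should preserve the Z geometry and the acetal.

Step 9
Reactants: 15 (2Z)-5,5-diethoxy-2-(4-methylpent-3-en-1-yn-1-yl)pent-2-enal
Product: 16 (2Z)-2-[(3,3-dimethyloxiran-2-yl)ethynyl]-5,5-diethoxypent-2-enal (racemic at the oxirane carbon)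
Conditions: mCPBA, NaHCO3, CH2Cl2, 0 °C
Reagents that add atoms: 3-chloroperoxybenzoic acid, OOC(=O)c1cccc(Cl)c1
Why: Prilezhaev epoxidation should be chemoselective for the electron-rich trisubstituted alkene over the formyl-conjugated one; the new oxirane CH is racemic and is destroyed in step 12.

Step 10
Reactants: 16 (2Z)-2-[(3,3-dimethyloxiran-2-yl)ethynyl]-5,5-diethoxypent-2-enal; 6 silyl dienolate
Product: 17 methyl (2E,5S,6Z)-6-[(3,3-dimethyloxiran-2-yl)ethynyl]-9,9-diethoxy-5-hydroxy-3-[3-(2-methyl-1,3-dioxolan-2-yl)propyl]nona-2,6-dienoate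
Conditions: 6 (1.5 equiv), Cu(OTf)2 (10 mol %), enantiopure Tol-BINAP (11 mol %), Bu4N[Ph3SiF2] (20 mol %), THF, −78 °C; then 0.5 M citric acid/THF, 0 °C
Reagents that add atoms: none
Why: In this fluoride-initiated, copper–bisphosphine-catalysed vinylogous Mukaiyama aldol the dienolate should attack the aldehyde carbonyl through its γ-carbon, the ligand sets C5 (the ligand enantiomer is chosen so that 5S is formed), and the s-trans dienolate gives the 2E enoate while any 2Z adduct lactonises and is removed.

Step 11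
Reactants: 17 methyl (2E,5S,6Z)-hydroxy dienoate
Product: 18 (2E,5S,6Z)-6-[(3,3-dimethyloxiran-2-yl)ethynyl]-9,9-diethoxy-5-hydroxy-3-[3-(2-methyl-1,3-dioxolan-2-yl)propyl]nona-2,6-dienoic acid
Conditions: LiOH, THF/MeOH/H2O, 0 → 23 °C; then 1 M HCl to pH 4, 0 °C
Reagents that add atoms: lithium hydroxide, [Li+].[OH-]
Why: Saponification (acyl–oxygen cleavage) frees the carboxylate that the key step needs; the 2E hydroxy acid cannot lactonise.

Step 12
Reactants: 18 (2E,5S,6Z)-hydroxy dienoic acid
Product: 21 (2R,3S,4E)-3-(2,2-diethoxyethyl)-4-(5,5-dimethylfuran-2(5H)-ylidene)-2-[5-(2-methyl-1,3-dioxolan-2-yl)pent-1-en-2-yl]-5-oxopentanoic acid, via oxy-Cope ynal 19 (not isolated), via cumulenol 20 (not isolated)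
Conditions: KH (2.5 equiv), 18-crown-6, THF, 0 → 23 °C (aprotic stage); then t-BuOH (10 equiv), 23 °C; pH 4 phosphate buffer
Reagents that add atoms: none
Why: Proposed new method: the dipotassium alkoxide–carboxylate of 18 undergoes an anionic oxy-Cope [3,3] shift (C4–C5 broken, C2–C7 formed) to the enolate of ynal 19, whose formyl-stabilised propargylic carbanion expels the oxirane oxygen through the alkyne (vinylogous E1cB at the O–CH bond) to give the alkoxide of cumulenol 20, and once t-BuOH is added this alkoxide adds to the cumulene carbon β to the formyl group while t-BuOH protonates the neighbouring carbon. The closest known reaction types are the anionic oxy-Cope rearrangement of aldol-derived 1,5-dien-3-olates and the base-catalysed isomerisation of 2-alkynyloxiranes via cumulenyl alkoxides; new is that the enolate released by the sigmatropic shift drives the second. The only ring closed is the dihydrofuran, by 5-endo attack of the tertiary alkoxide on the in-plane π bond of the cumulene, so the three-membered oxirane is expanded to the five-membered ring by formal insertion of the two alkyne carbons into its O–CH bond. C2 and C3 are both set in the chair transition state: the 6Z-disposed C8 chain must sit axial, which by A1,3 strain forces H-5 axial and the 5S oxygen equatorial, and with the 2E carboxylate equatorial this chair should transmit 5S into 2R,3S. The step needs the concerted shift to outrun retro-aldol fragmentation and 5-endo-dig addition of the C5 alkoxide to the alkyne, and it needs H-2 to survive; the carboxylate (poorly anion-stabilising, non-enolisable) secures the first and third, and the aprotic first stage, which offers no proton to a vinyl anion, the second. The 4E geometry of the push–pull alkene is expected to be the thermodynamic one (branched C3 next to the ring oxygen, formyl next to H-3′) and can be reached by reversible alkoxide addition.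

Step 13
Reactants: 21 (2R,3S,4E)-bis-acetal acid
Product: 22 (2R,3S,4E)-4-(5,5-dimethylfuran-2(5H)-ylidene)-5-oxo-2-(6-oxohept-1-en-2-yl)-3-(2-oxoethyl)pentanoic acid (CNP0150297.1)
Conditions: 1 M HCl/THF (1:4), 0 → 23 °C
Reagents that add atoms: water, O
Why: Acid-catalysed hydrolysis of the diethyl acetal and the dioxolane should unveil the aldehyde and the ketone, while the vinylogous formate, whose ring oxygen is deactivated by conjugation, should survive and settle in the 4E geometry.

**Compound list**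

1 | 2-(3-chloropropyl)-2-methyl-1,3-dioxolane | CC1(CCCCl)OCCO1 | starting material
2 | diketene (4-methylideneoxetan-2-one) | C=C1CC(=O)O1 | starting material
3 | [3-(2-methyl-1,3-dioxolan-2-yl)propyl]magnesium chloride | CC1(CCC[Mg]Cl)OCCO1 | intermediate
4 | 3-methylidene-6-(2-methyl-1,3-dioxolan-2-yl)hexanoic acid | C=C(CCCC1(C)OCCO1)CC(=O)O | intermediate
5 | methyl 3-methylidene-6-(2-methyl-1,3-dioxolan-2-yl)hexanoate | C=C(CCCC1(C)OCCO1)CC(=O)OC | intermediate
6 | 1-methoxy-3-[3-(2-methyl-1,3-dioxolan-2-yl)propyl]-1-(trimethylsilyloxy)buta-1,3-diene | C=C(CCCC1(C)OCCO1)C=C(OC)O[Si](C)(C)C | intermediate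
7 | 4,4-diethoxybut-1-yne | C#CCC(OCC)OCC | starting material
8 | 5,5-diethoxypent-2-yn-1-ol | OCC#CCC(OCC)OCC | intermediate
9 | (2E)-5,5-diethoxy-2-(tributylstannyl)pent-2-en-1-ol | OC/C([Sn](CCCC)(CCCC)CCCC)=C\CC(OCC)OCC | intermediate
10 | (2E)-5,5-diethoxy-2-iodopent-2-en-1-ol | OC/C(I)=C\CC(OCC)OCC | intermediate
11 | ethynyltrimethylsilane | C#C[Si](C)(C)C | starting material
12 | 1-bromo-2-methylprop-1-ene | CC(C)=CBr | starting material
13 | trimethyl(4-methylpent-3-en-1-yn-1-yl)silane | CC(C)=CC#C[Si](C)(C)C | intermediate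
14 | (2Z)-5,5-diethoxy-2-(4-methylpent-3-en-1-yn-1-yl)pent-2-en-1-ol | OC/C(C#CC=C(C)C)=C\CC(OCC)OCC | intermediate
15 | (2Z)-5,5-diethoxy-2-(4-methylpent-3-en-1-yn-1-yl)pent-2-enal | O=C/C(C#CC=C(C)C)=C\CC(OCC)OCC | intermediate
16 | (2Z)-2-[(3,3-dimethyloxiran-2-yl)ethynyl]-5,5-diethoxypent-2-enal (racemic oxirane carbon) | O=C/C(C#CC1OC1(C)C)=C\CC(OCC)OCC | intermediate
17 | methyl (2E,5S,6Z)-6-[(3,3-dimethyloxiran-2-yl)ethynyl]-9,9-diethoxy-5-hydroxy-3-[3-(2-methyl-1,3-dioxolan-2-yl)propyl]nona-2,6-dienoate (both oxirane epimers) | COC(=O)/C=C(CCCC1(C)OCCO1)/C[C@H](O)/C(C#CC2OC2(C)C)=C\CC(OCC)OCC | intermediate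
18 | (2E,5S,6Z)-6-[(3,3-dimethyloxiran-2-yl)ethynyl]-9,9-diethoxy-5-hydroxy-3-[3-(2-methyl-1,3-dioxolan-2-yl)propyl]nona-2,6-dienoic acid (both oxirane epimers) | OC(=O)/C=C(CCCC1(C)OCCO1)/C[C@H](O)/C(C#CC2OC2(C)C)=C\CC(OCC)OCC | intermediate
19 | (2R,3R)-3-(2,2-diethoxyethyl)-6-(3,3-dimethyloxiran-2-yl)-4-formyl-2-[5-(2-methyl-1,3-dioxolan-2-yl)pent-1-en-2-yl]hex-5-ynoic acid (C4 and oxirane carbon unfixed; formed as its dipotassium enolate) | C=C(CCCC1(C)OCCO1)[C@H](C(=O)O)[C@H](CC(OCC)OCC)C(C=O)C#CC2OC2(C)C | intermediate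
20 | (2R,3S)-3-(2,2-diethoxyethyl)-4-formyl-8-hydroxy-8-methyl-2-[5-(2-methyl-1,3-dioxolan-2-yl)pent-1-en-2-yl]nona-4,5,6-trienoic acid (formed as its dipotassium salt) | C=C(CCCC1(C)OCCO1)[C@H](C(=O)O)[C@H](CC(OCC)OCC)C(C=O)=C=C=CC(C)(C)O | intermediate
21 | (2R,3S,4E)-3-(2,2-diethoxyethyl)-4-(5,5-dimethylfuran-2(5H)-ylidene)-2-[5-(2-methyl-1,3-dioxolan-2-yl)pent-1-en-2-yl]-5-oxopentanoic acid | C=C(CCCC1(C)OCCO1)[C@H](C(=O)O)[C@H](CC(OCC)OCC)/C(C=O)=C2/C=CC(C)(C)O2 | intermediate
22 | (2R,3S,4E)-4-(5,5-dimethylfuran-2(5H)-ylidene)-5-oxo-2-(6-oxohept-1-en-2-yl)-3-(2-oxoethyl)pentanoic acid | C=C(CCCC(C)=O)[C@H](C(=O)O)[C@H](CC=O)/C(C=O)=C1/C=CC(C)(C)O1 | target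

**Step count and risks**

Total steps: 13. Longest linear sequence: 9 steps (steps 4, 5, 7, 8, 9, 10, 11, 12, 13 from 4,4-diethoxybut-1-yne).

Steps most likely to fail:

1. Step 12 (Proposed new method). The dienolate may fragment heterolytically (retro-aldol) instead of shifting in concert, which would erase the chirality transfer. The C5 alkoxide may also add 5-endo-dig to the alkyne before the shift, or the cumulene may oligomerise before it closes. Fallback with known chemistry, setting out from 18 and returning at 21: silylation of 18 (TBSCl, imidazole, DMF) should give the bis-silyl derivative tert-butyldimethylsilyl (2E,5S,6Z)-5-(tert-butyldimethylsilyloxy)dienoate F1. Heating F1 (PhMe, 150 °C, sealed) should effect the neutral siloxy-Cope rearrangement through the same chair to the silyl enol ether/silyl ester F2. Et3N·3HF (THF, 0 °C) then releases ynal 19, now isolated, and t-BuOK/t-BuOH/18-crown-6 in THF carries out the base-catalysed alkynyloxirane isomerisation to 21.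

2. Step 10. Facial selectivity at the aldehyde may be insufficient, some dienolate may attack through its α-carbon, or the phosphine may isomerise the Z enal. Fallback, setting out from 5 and 16 and returning at 17: precomplexation of ester 5 and enal 16 with Al(O-2,6-Ph2C6H3)3 (PhMe, −78 °C) and deprotonation with LiN(iPr)2 should give the γ-aldol as the racemate at C5, methyl (2E,5RS,6Z)-hydroxy dienoate F3. A lipase (Burkholderia cepacia lipase, vinyl acetate, t-BuOMe, 30 °C) should then acylate the 5R alcohol to the (5R)-acetate F4 and leave (5S)-17, which is separated and enters step 11.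

3. Step 5. Tin may be delivered to the distal alkyne carbon, giving the regioisomeric stannane and iodide. Fallback, setting out from 7 and returning at 10: carboxylation of 7 (n-BuLi, ClCO2Me, THF, −78 °C) gives methyl 5,5-diethoxypent-2-ynoate F5. Hydrostannation of the alkynoate (Bu3SnH, Pd(PPh3)4, THF), which places tin reliably α to the ester by syn addition, gives methyl (2E)-5,5-diethoxy-2-(tributylstannyl)pent-2-enoate F6. Iododestannylation (I2, CH2Cl2) gives methyl (2E)-5,5-diethoxy-2-iodopent-2-enoate F7, and i-Bu2AlH (CH2Cl2, −78 °C) reduces F7 to 10.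

**Further compounds**

F1 | step 12 | tert-butyldimethylsilyl (2E,5S,6Z)-5-(tert-butyldimethylsilyloxy)-6-[(3,3-dimethyloxiran-2-yl)ethynyl]-9,9-diethoxy-3-[3-(2-methyl-1,3-dioxolan-2-yl)propyl]nona-2,6-dienoate | CC(C)(C)[Si](C)(C)OC(=O)/C=C(CCCC1(C)OCCO1)/C[C@H](O[Si](C)(C)C(C)(C)C)/C(C#CC2OC2(C)C)=C\CC(OCC)OCC
F2 | step 12 | tert-butyldimethylsilyl (2R,3S)-4-[(tert-butyldimethylsilyloxy)methylidene]-3-(2,2-diethoxyethyl)-6-(3,3-dimethyloxiran-2-yl)-2-[5-(2-methyl-1,3-dioxolan-2-yl)pent-1-en-2-yl]hex-5-ynoate | C=C(CCCC1(C)OCCO1)[C@H](C(=O)O[Si](C)(C)C(C)(C)C)[C@H](CC(OCC)OCC)C(C#CC2OC2(C)C)=CO[Si](C)(C)C(C)(C)C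
F3 | step 10 | methyl (2E,5RS,6Z)-6-[(3,3-dimethyloxiran-2-yl)ethynyl]-9,9-diethoxy-5-hydroxy-3-[3-(2-methyl-1,3-dioxolan-2-yl)propyl]nona-2,6-dienoate | COC(=O)/C=C(CCCC1(C)OCCO1)/CC(O)/C(C#CC2OC2(C)C)=C\CC(OCC)OCC
F4 | step 10 | methyl (2E,5R,6Z)-5-acetoxy-6-[(3,3-dimethyloxiran-2-yl)ethynyl]-9,9-diethoxy-3-[3-(2-methyl-1,3-dioxolan-2-yl)propyl]nona-2,6-dienoate | COC(=O)/C=C(CCCC1(C)OCCO1)/C[C@@H](OC(C)=O)/C(C#CC2OC2(C)C)=C\CC(OCC)OCC
F5 | step 5 | methyl 5,5-diethoxypent-2-ynoate | COC(=O)C#CCC(OCC)OCC
F6 | step 5 | methyl (2E)-5,5-diethoxy-2-(tributylstannyl)pent-2-enoate | COC(=O)/C([Sn](CCCC)(CCCC)CCCC)=C\CC(OCC)OCC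
F7 | step 5 | methyl (2E)-5,5-diethoxy-2-iodopent-2-enoate | COC(=O)/C(I)=C\CC(OCC)OCC
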